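#### Analysis of the target

- Target 10 is an isoflavone. It is a 4H-chromen-4-one made of benzo ring A (C4a, C5, C6, C7, C8, C8a) and pyranone ring C (O1, C2, C3, C4), and it carries ring B (C1'–C6') at C3.
- Ring A is pentasubstituted and has four contiguous oxygens: O1 at C8a, free OH at C8 and C7, and OMe at C6. Only C5 carries hydrogen.
- Ring B carries C3'-OH, C4'-OMe and C5'-OMe. It is joined through C1', which lies para to C4'-OMe and meta to both C3'-OH and C5'-OMe.
- There is no stereocentre and no stereogenic double bond. C2' and C6' carry only hydrogen, so rotation about C3–C1' is free and the molecule is achiral.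
- Three groups are sensitive. The C7/C8 catechol suffers from air, base and any oxidant. The pyranone is opened at C2 by hard nucleophiles. The C2=C3 bond can be hydrogenated.
- The difficulty is regiochemical. Three OH and three OMe groups must each be placed as what they are, because no late selective methylation or demethylation is credible. C4'-OMe and any C7/C8 ether are equally hindered and equally labile.
- The strategy rests on C1'. As a carbon meta to both flanking donors, it cannot be reached by electrophilic substitution. It is, however, exactly the β-carbon (C3) of the o-quinone monoketal 7 that forms when 2,3-dimethoxyphenol 6 is oxidized at the carbon that becomes C4'. The C3–C1' bond can therefore be made as a union of two nucleophilic carbons, by dearomatizing polarity reversal of ring B.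

#### Retrosynthetic reasoning

**10 ⇒ 9.** Only the two O-benzyl bonds at C7-O and C8-O are cut.
- The catechol is the most fragile part of 10, so it is released last, by a neutral and non-oxidative reaction that leaves the three methyl ethers alone.
- C3'-OH needs no protecting group because of the way ring B enters.

**9 ⇒ 5 + 6 (through 8 and 7); key disconnection.** Two bonds are cut: C3–C1' (ring C to ring B) and O1–C2 (closure of ring C).
- The precursors are the open-chain enaminone 5 and the unfunctionalized, unprotected phenol 6. No halogen, boron or protecting group is placed on ring B.
- Both carbons to be joined are nucleophilic: the α-carbon of 5 and a ring carbon of 6. Two-electron oxidation of 6 to the dienone ketal 7 reverses the polarity of ring B.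
- In 7 the carbonyl carbon is the future C3'. The ketal carbon is the future C4'. The β-carbon is the future C1'.
- Conjugate addition and loss of one ketal methoxy group restore the arene (8) with C3'-OH free and C4'-OMe and C5'-OMe in place.
- The new OH lies meta to the new bond, so ring B cannot close a benzofuran onto the enamine carbon. Only the ring A phenol can capture that carbon, which closes ring C with loss of the amine.
- A cut at C4–C4a would need a free tetraoxygenated phenol. A cut at O1–C8a would face two non-equivalent ortho positions on ring A. Both were judged worse.
- The forward reaction has to achieve three things: dearomatization at the OMe-bearing ortho carbon of 6, β-selective attack on 7, and ring closure in the same flask.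

**5 ⇒ 4.** The C2=C3 bond is cut. C2 comes from a formamide acetal that condenses with the methyl ketone of 4. This one step brings in the last skeletal carbon, makes C3 a soft nucleophile, and equips C2 with the leaving group needed for ring closure.

**4 ⇒ 3 ⇒ 2.** The C6–OMe bond (C5 of the acetophenone) is cut back to a C–Br bond and then to C–H.
- The position is para to the phenol OH that becomes O1, ortho to a benzyloxy group and meta to the acyl group.
- Bromination can therefore go nowhere else, and a copper-catalysed C–O coupling then places the methoxy group.
- The fourth oxygen of ring A is thus added to a cheap trioxygenated ring, and no tetraoxygenated benzene has to be bought or built.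

**2 ⇒ 1.** The two O-benzyl bonds are cut. In 1 the hydrogen bond between C2-OH and the acetyl oxygen separates the future O1 from the future C7/C8 oxygens, so a simple double alkylation suffices.

#### Alternatives that were turned down

**Alternative 1:** the textbook deoxybenzoin route.
- Disconnection: C4–C4a, and the one-carbon unit C2 (bonds C2–C3 and O1–C2).
- Forward key step: Friedel–Crafts (Hoesch-type) acylation of 4-methoxybenzene-1,2,3-triol A1 with (3-hydroxy-4,5-dimethoxyphenyl)acetic acid A2 under a boron Lewis acid. This gives the deoxybenzoin A3, which is then formylated and cyclized with a Vilsmeier-type reagent.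
- Reasons for turning it down:
  - Neither building block is a common article of commerce.
  - A1 would come from a Dakin oxidation and autoxidizes like pyrogallol.
  - A1 offers two doubly activated free positions, one para to C3-OH and ortho to C1-OH, the other para to C2-OH and ortho to OMe.
  - A2 needs a three- to four-step homologation of an aldehyde.
  - The steps are spent on the building blocks, and the C1 reagent then meets four free phenols.

**Alternative 2:** cross-coupling on the finished chromone.
- Disconnection: C3–C1' alone.
- Forward key step: iodocyclization of 5 to 7,8-bis(benzyloxy)-3-iodo-6-methoxy-4H-chromen-4-one A4, then Suzuki–Miyaura coupling with [3-(benzyloxy)-4,5-dimethoxyphenyl]boronic acid A5.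
- Reasons for turning it down:
  - Both carbons must first be functionalized, with iodine at C3 and boron at C1'.
  - C1' cannot be halogenated directly, because substitution on a 1,2,3-trioxygenated benzene goes ortho and para to the outer donors.
  - A5 therefore costs a multistep detour with its own protecting group.
  - Ring closure and C–C bond formation become separate operations with stoichiometric iodine and boron waste, and the route grows by two to three steps.
- It is the most reliable plan and is kept only as the safety net for step 5.

**Alternative 3:** the biomimetic 1,2-aryl shift.
- Disconnection: C3–C1' is formed by migration of ring B from C2.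
- Forward key step: Claisen–Schmidt condensation of 4 with 3-(benzyloxy)-4,5-dimethoxybenzaldehyde A6 gives chalcone A7. Oxidative rearrangement with a thallium(III) or iodine(III) reagent in an alcohol gives the racemic acetal A8, which cyclizes in acid.
- Reasons for turning it down:
  - The oxidant meets ring A, a hydroquinone monoether (C8a-OH para to C6-OMe). This ring is oxidized faster than the electron-poor enone C=C, so a third protecting group on the C8a oxygen would have to be put on and taken off.
  - The para-methoxy group of the migrating ring is twisted out of conjugation by two ortho neighbours. Phenonium bridging is weakened, and solvent addition without migration gains ground.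
  - Ring B needs its own protection.
  - The count exceeds that of the chosen route by at least three steps.

Key step: step 5

Assumption (remark on the chemistry): the given SMILES contains no stereocentre and no stereogenic double bond. Target 10 is achiral, the request for a single enantiomer has no object, and no stereocontrol is planned.

#### Route

**Step 1**
Reactants: 1 2',3',4'-trihydroxyacetophenone (gallacetophenone)
Product: 2 1-[3,4-bis(benzyloxy)-2-hydroxyphenyl]ethan-1-one
Conditions: BnBr (2.05 equiv), K2CO3 (2.2 equiv), DMF, Ar, rt → 40 °C
Reagents that add atoms: benzyl bromide, BrCc1ccccc1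
Why: Williamson etherification; C2-OH is tied to the acetyl oxygen by an intramolecular hydrogen bond and is the least acidic and least nucleophilic of the three, so two equivalents of benzyl bromide should go to C4-OH (para to the carbonyl, most acidic) and then to C3-OH; argon keeps the pyrogallol-type triol from autoxidation in base.

**Step 2**
Reactants: 2 1-[3,4-bis(benzyloxy)-2-hydroxyphenyl]ethan-1-one
Product: 3 1-[3,4-bis(benzyloxy)-5-bromo-2-hydroxyphenyl]ethan-1-one
Conditions: NBS (1.0 equiv), MeCN, 0 °C, dark
Reagents that add atoms: N-bromosuccinimide, O=C1CCC(=O)N1Br
Why: Electrophilic aromatic bromination; C5 is para to the free C2-OH, ortho to C4-OBn and meta to the acetyl group, whereas the only other free position, C6, is ortho to the acetyl group and meta to the phenol, so one regioisomer is expected; ionic conditions at 0 °C leave the benzylic CH2 groups and the methyl ketone alone.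

**Step 3**
Reactants: 3 1-[3,4-bis(benzyloxy)-5-bromo-2-hydroxyphenyl]ethan-1-one
Product: 4 1-[3,4-bis(benzyloxy)-2-hydroxy-5-methoxyphenyl]ethan-1-one
Conditions: NaOMe (5 equiv, 25% in MeOH), CuBr (20 mol%), DMF, Ar, 110 °C; dilute HCl work-up
Reagents that add atoms: sodium methoxide, [Na+].[O-]C
Why: Copper-catalysed Ullmann-type C–O coupling of an aryl bromide with methoxide, the reaction type that converts bromophenol aldehydes and ketones into their methoxy analogues without protection of the phenol; benzyl ethers are inert to methoxide, and the phenoxide form of the substrate damps the aldol reactivity of the ketone.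

**Step 4**
Reactants: 4 1-[3,4-bis(benzyloxy)-2-hydroxy-5-methoxyphenyl]ethan-1-one
Product: 5 (E)-1-[3,4-bis(benzyloxy)-2-hydroxy-5-methoxyphenyl]-3-(dimethylamino)prop-2-en-1-one
Conditions: DMF-DMA (2 equiv), toluene, 95 °C
Reagents that add atoms: N,N-dimethylformamide dimethyl acetal, COC(OC)N(C)C
Why: Condensation of the methyl ketone with the amide acetal gives the push-pull (E)-enaminone, the standard C1 homologation of o-hydroxyacetophenones; it brings in the future C2 and makes the future C3 a soft carbon nucleophile, and the chelated phenol is not methylated at this temperature.

**Step 5**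
Reactants: 5 (E)-1-[3,4-bis(benzyloxy)-2-hydroxy-5-methoxyphenyl]-3-(dimethylamino)prop-2-en-1-one; 6 2,3-dimethoxyphenol
Product: 9 7,8-bis(benzyloxy)-3-(3-hydroxy-4,5-dimethoxyphenyl)-6-methoxy-4H-chromen-4-one, via masked o-benzoquinone 7 (not isolated), via α-aryl enaminone 8 (not isolated)
Conditions: 6 (1.6 equiv), PhI(OAc)2 (1.5 equiv), MeOH, 0 °C, 20 min; then 5 (1.0 equiv) in MeOH–CH2Cl2, 0 → 45 °C
Reagents that add atoms: methanol, CO
Why: Proposed new method: PhI(OAc)2 binds the phenol oxygen of 6 and methanol attacks the ortho carbon that already carries OMe, the only ring position at which the developing cation is an oxocarbenium ion, which gives the masked o-benzoquinone 7 (iodine(III) oxidative dearomatization, known for 2-methoxyphenols). In 7 the C5-OMe group pushes electron density to C4, C2 and the carbonyl oxygen but not to C3, and C5 itself is substituted and flanked by the ketal, so the β-carbon C3 is the one open soft electrophilic site, and it is the carbon that becomes C1'. The nucleophilic α-carbon of 5 (future C3) adds there in Michael fashion, as in the first step of a Nenitzescu reaction, and loss of the C1'-H proton and of one ketal methoxy group (vinylogous 1,4-elimination driven by aromatization) gives 8 with C3'-OH free and C4'-OMe and C5'-OMe in place; since this OH is meta to the new bond, the benzofuran closure of the Nenitzescu manifold is impossible. The chelated C2-OH of ring A then adds to the enaminone β-carbon (future C2) and dimethylamine leaves, a 6-endo-trig oxa-Michael addition–elimination that forms O1–C2 and closes the pyranone ring. The closest known reaction types are the Michael addition/rearomatization of indoles, electron-rich arenes and 1,3-dicarbonyl compounds to masked o-benzoquinones and to 3-methoxy-o-benzoquinone (which takes up the nucleophile at C5, the corresponding carbon), and the domino C–H functionalization/chromone annulation of o-hydroxyaryl enaminones with halogen, sulfur and aryl electrophiles; their combination is new. The step needs conjugate (β) attack and not attack para to the ring oxygen through an ionized ketal, which is secured by the absence of any acid stronger than the acetic acid released by the oxidant, and it needs the complete absence of iodine(III) when 5 is added, which is secured by the slight excess of 6 over the oxidant, because ring A of 5 is a hydroquinone monoether. The acetic acid also ties up the dimethylamine, which would otherwise consume 7. No stereocentre is formed.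

**Step 6**
Reactants: 9 7,8-bis(benzyloxy)-3-(3-hydroxy-4,5-dimethoxyphenyl)-6-methoxy-4H-chromen-4-one
Product: 10 7,8-dihydroxy-3-(3-hydroxy-4,5-dimethoxyphenyl)-6-methoxy-4H-chromen-4-one (target)
Conditions: H2 (1 atm), 10% Pd/C, EtOAc–MeOH, rt; filtration and concentration under Ar
Reagents that add atoms: none
Why: Hydrogenolysis of the two aryl benzyl ethers; the methyl ethers and the free C3'-OH are untouched, and at 1 atm and room temperature O-benzyl cleavage should be much faster than saturation of the trisubstituted, vinylogous-ester C2=C3 bond; the catechol is handled under argon.

#### Compound list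

1 | 2',3',4'-trihydroxyacetophenone (gallacetophenone) | CC(=O)c1ccc(O)c(O)c1O | starting material
2 | 1-[3,4-bis(benzyloxy)-2-hydroxyphenyl]ethan-1-one | CC(=O)c1ccc(OCc2ccccc2)c(OCc2ccccc2)c1O | intermediate
3 | 1-[3,4-bis(benzyloxy)-5-bromo-2-hydroxyphenyl]ethan-1-one | CC(=O)c1cc(Br)c(OCc2ccccc2)c(OCc2ccccc2)c1O | intermediate
4 | 1-[3,4-bis(benzyloxy)-2-hydroxy-5-methoxyphenyl]ethan-1-one | CC(=O)c1cc(OC)c(OCc2ccccc2)c(OCc2ccccc2)c1O | intermediate
5 | (E)-1-[3,4-bis(benzyloxy)-2-hydroxy-5-methoxyphenyl]-3-(dimethylamino)prop-2-en-1-one | CN(C)/C=C/C(=O)c1cc(OC)c(OCc2ccccc2)c(OCc2ccccc2)c1O | intermediate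
6 | 2,3-dimethoxyphenol | COc1cccc(O)c1OC | starting material
7 | 5,6,6-trimethoxycyclohexa-2,4-dien-1-one (masked o-benzoquinone, not isolated) | COC1=CC=CC(=O)C1(OC)OC | intermediate
8 | 1-[3,4-bis(benzyloxy)-2-hydroxy-5-methoxyphenyl]-3-(dimethylamino)-2-(3-hydroxy-4,5-dimethoxyphenyl)prop-2-en-1-one (push-pull C=C, configurationally labile, not isolated) | CN(C)C=C(C(=O)c1cc(OC)c(OCc2ccccc2)c(OCc2ccccc2)c1O)c1cc(O)c(OC)c(OC)c1 | intermediate
9 | 7,8-bis(benzyloxy)-3-(3-hydroxy-4,5-dimethoxyphenyl)-6-methoxy-4H-chromen-4-one | COc1cc2c(=O)c(-c3cc(O)c(OC)c(OC)c3)coc2c(OCc2ccccc2)c1OCc1ccccc1 | intermediate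
10 | 7,8-dihydroxy-3-(3-hydroxy-4,5-dimethoxyphenyl)-6-methoxy-4H-chromen-4-one (achiral) | COc1cc2c(=O)c(-c3cc(O)c(OC)c(OC)c3)coc2c(O)c1O | target

#### Step count and least certain steps

Total step count: 6. Longest linear sequence: 6 steps (1 → 10). Compound 6 enters step 5 as bought.

**Step 5 (key step, proposed new method).**
- The most likely failure is a conjugate addition that is too slow. The C5-OMe group raises the LUMO of the dienone as a whole, and side processes may then take over:
  - acid-induced ring closure of the enaminone without arylation;
  - [4+2] cycloaddition of the dienone with itself or with the enaminone C=C;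
  - electron transfer from the hydroquinone-monoether ring A to the dienone;
  - attack para to the ring oxygen after ionization of the ketal;
  - partial para-oxidation of the phenol in the first stage.
- The fallback uses known chemistry. It sets out from 5 and 6 and comes back at 9.
- Iodine in chloroform cyclizes 5 to 7,8-bis(benzyloxy)-3-iodo-6-methoxy-4H-chromen-4-one F1, which is identical with A4.
- Compound 6 is masked in the flask as its O-boryl ether with pinacolborane. An iridium/bipyridine-catalysed, sterically governed C–H borylation then acts at the only C–H bond without an ortho neighbour. This gives 2,3-dimethoxy-5-(4,4,5,5-tetramethyl-1,3,2-dioxaborolan-2-yl)phenol F2.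
- Suzuki–Miyaura coupling of the two (Pd(dppf)Cl2, K2CO3, dioxane–water) gives 9.

**Step 3.**
- The substrate reacts as an electron-rich phenoxide, so the C–O coupling may be slow. Hydrodebromination and aldol-type self-condensation of the methyl ketone in hot alkoxide may then compete.
- The fallback replaces halogenation and coupling by direct C–H oxidation. It sets out from 2 and comes back at 4, bypassing step 2 as well.
- Elbs persulfate oxidation (para to the phenol, the classical reaction of 2-hydroxy-3,4-dialkoxyacetophenones) gives 1-[3,4-bis(benzyloxy)-2,5-dihydroxyphenyl]ethan-1-one F3.
- Its non-chelated C5-OH is methylated selectively with one equivalent of methyl iodide and potassium carbonate, which gives 4.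

**Step 1.**
- Discrimination between the three hydroxyl groups may be incomplete, through over-alkylation at the chelated C2-OH or a stop at the mono-ether. The triol may also autoxidize in base.
- The fallback turns the problem around. It sets out from 1 and comes back at 2.
- Exhaustive benzylation gives 1-[2,3,4-tris(benzyloxy)phenyl]ethan-1-one F4.
- Magnesium bromide etherate then removes only the benzyl group ortho to the carbonyl by chelation-controlled cleavage, which gives 2.

**Step 6.**
- The C2=C3 bond may be saturated before the second, hindered benzyl ether has left. The freed catechol may be oxidized on the catalyst during filtration in air.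
- The fallback is non-reductive. It sets out from 9 and comes back at 10.
- Boron trichloride with pentamethylbenzene as cation scavenger in dichloromethane at −78 °C cleaves aryl benzyl ethers by a Lewis-acid, carbocation-transfer mechanism. It touches neither aryl methyl ethers nor the enone. This fallback makes no new compound (F0).

#### Further compounds

F1 | step 5 | 7,8-bis(benzyloxy)-3-iodo-6-methoxy-4H-chromen-4-one | COc1cc2c(=O)c(I)coc2c(OCc2ccccc2)c1OCc1ccccc1
F2 | step 5 | 2,3-dimethoxy-5-(4,4,5,5-tetramethyl-1,3,2-dioxaborolan-2-yl)phenol | COc1cc(B2OC(C)(C)C(C)(C)O2)cc(O)c1OC
F3 | step 3 | 1-[3,4-bis(benzyloxy)-2,5-dihydroxyphenyl]ethan-1-one | CC(=O)c1cc(O)c(OCc2ccccc2)c(OCc2ccccc2)c1O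
F4 | step 1 | 1-[2,3,4-tris(benzyloxy)phenyl]ethan-1-one | CC(=O)c1ccc(OCc2ccccc2)c(OCc2ccccc2)c1OCc1ccccc1
F0 | step 6 | none | none
A1 | alternative 1 | 4-methoxybenzene-1,2,3-triol | COc1ccc(O)c(O)c1O
A2 | alternative 1 | (3-hydroxy-4,5-dimethoxyphenyl)acetic acid | COc1cc(CC(=O)O)cc(O)c1OC
A3 | alternative 1 | 2-(3-hydroxy-4,5-dimethoxyphenyl)-1-(2,3,4-trihydroxy-5-methoxyphenyl)ethan-1-one | COc1cc(C(=O)Cc2cc(O)c(OC)c(OC)c2)c(O)c(O)c1O
A4 | alternative 2 | 7,8-bis(benzyloxy)-3-iodo-6-methoxy-4H-chromen-4-one | COc1cc2c(=O)c(I)coc2c(OCc2ccccc2)c1OCc1ccccc1
A5 | alternative 2 | [3-(benzyloxy)-4,5-dimethoxyphenyl]boronic acid | COc1cc(B(O)O)cc(OCc2ccccc2)c1OC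
A6 | alternative 3 | 3-(benzyloxy)-4,5-dimethoxybenzaldehyde | COc1cc(C=O)cc(OCc2ccccc2)c1OC
A7 | alternative 3 | (E)-1-[3,4-bis(benzyloxy)-2-hydroxy-5-methoxyphenyl]-3-[3-(benzyloxy)-4,5-dimethoxyphenyl]prop-2-en-1-one | COc1cc(C(=O)/C=C/c2cc(OCc3ccccc3)c(OC)c(OC)c2)c(O)c(OCc2ccccc2)c1OCc1ccccc1
A8 | alternative 3 | 1-[3,4-bis(benzyloxy)-2-hydroxy-5-methoxyphenyl]-2-[3-(benzyloxy)-4,5-dimethoxyphenyl]-3,3-dimethoxypropan-1-one (racemic) | COc1cc(C(=O)C(C(OC)OC)c2cc(OCc3ccccc3)c(OC)c(OC)c2)c(O)c(OCc2ccccc2)c1OCc1ccccc1
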